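Numbering: decalin C1–C10 (C1 carbinol, C3 C–Cl, C4 quaternary with the side chain, C5/C10 ring fusion, C7=C8, C9 CH–CHO), C11 = formyl carbon, C12 = ester carbon; β = the face of the C10 methyl group.
Cuts: (a) the side-chain C=C, back to a C4 allyl group; (b) C9 epimer and lactol, back to an 11→1α γ-lactone; (c) C9–C10 and C7–C8 together (retro-Diels–Alder), which opens ring B and the lactone to the vinylcyclohexenyl ester 15; (d) ring A back to 2-methylcyclohex-2-enone.
Enabling feature: O1 stands 1,3 to C11 across quaternary C10 (array O1–C1–C10–C9–C11), so O1 can carry C9≡C8 as a mixed acetylenedicarboxylate. Ring B, with vicinal carbonyl carbons on C8 and C9, is the retron of the diene C10=C5–C6=C7 plus that alkyne.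
Forward order: ring A first (allylation, chlorinative 1,2-shift, C1 oxygenation, vinylation). Ring B and the lactone then form in one cycloaddition, followed by conversion of the 1,4-diene to Δ7 (isomerisation, then 1,6-reduction), the side chain, and lactone → aldehyde.
Stereochemistry relay: carbinol C5 of 2 (Ti/BINOL) → C4 and C3 (anti 1,2-shift) → C1 (axial borylation trans to Cl) → C10 (tether) → C5 (thermodynamic trans fusion) → C9 (kinetic axial protonation). The E-alkene comes from cross metathesis.

Key step: step 12

Assumption: (S)-BINOL is taken to give the (S)-carbinol 2; if the sense of induction is the reverse, (R)-BINOL is used and nothing else changes.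
Remark: ring atoms of the monocyclic compounds are referred to by their final numbers. The carbonyl carbon of 1 is C5, its methyl-bearing carbon is C4, and C3, C2, C1 and C10 follow round the ring.

Step 1
Reactants: 1 2-methylcyclohex-2-en-1-one
Product: 2 (S)-1-allyl-2-methylcyclohex-2-en-1-ol
Conditions: Sn(CH2CH=CH2)4, Ti(OiPr)4 (20 mol %), (S)-BINOL (20 mol %), i-PrOH, CH2Cl2, rt
Reagents that add atoms: tetraallylstannane, C=CC[Sn](CC=C)(CC=C)CC=C
Why: Catalytic asymmetric 1,2-allylation of a ketone with a titanium BINOLate, a reaction type suited to α-substituted cyclic enones because the two carbonyl flanks differ strongly, sets the C5 carbinol centre (allyl α, OH β) from which every other centre is relayed.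

Step 2
Reactants: 2 (S)-1-allyl-2-methylcyclohex-2-en-1-ol
Product: 3 (2S,3S)-2-allyl-3-chloro-2-methylcyclohexan-1-one (Cl trans to allyl)
Conditions: TsN(Cl)Na (chloramine-T), ZnCl2 (20 mol %), MeCN, 0 °C to rt
Reagents that add atoms: chloramine-T, Cc1ccc(cc1)S(=O)(=O)[N-]Cl.[Na+]
Why: Halonium-induced semipinacol rearrangement of a tertiary allylic alcohol: Cl+ adds to the trisubstituted ring alkene on the face opposite the pseudoaxial allyl group, and that group shifts from C5 to the tertiary end C4 antiperiplanar to the C–Cl bond, which sets C4 (allyl α, methyl β) and C3 (Cl β) in one stereospecific event and gives a β-chloro ketone that cannot eliminate because its α-carbon is quaternary.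

Step 3
Reactants: 3 (2S,3S)-2-allyl-3-chloro-2-methylcyclohexan-1-one
Product: 4 (2S,3S)-2-allyl-3-chloro-2,6-dimethylcyclohexan-1-one (mixture of C6 epimers)
Conditions: LiN(i-Pr)2, THF, −78 °C; MeI, −78 to 0 °C
Reagents that add atoms: iodomethane, CI
Why: Enolate alkylation in which only C10 can be deprotonated because C4 is quaternary; the new centre is of no consequence since it becomes sp2 in step 4.

Step 4
Reactants: 4 (2S,3S)-2-allyl-3-chloro-2,6-dimethylcyclohexan-1-one
Product: 6 (5S,6S)-6-allyl-5-chloro-2,6-dimethylcyclohex-2-en-1-one, via trimethylsilyl enol ether 5 (not isolated)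
Conditions: Me3SiOTf, Et3N, CH2Cl2, 0 °C; then Pd(OAc)2 (1.05 equiv), MeCN, rt
Reagents that add atoms: trimethylsilyl trifluoromethanesulfonate, C[Si](C)(C)OS(=O)(=O)C(F)(F)F (its silyl group stays only in 5)
Why: Saegusa–Ito oxidation of the only possible (tetrasubstituted) silyl enol ether gives the endocyclic 2-methyl enone C5(=O)–C10(Me)=C1 at room temperature under near-neutral conditions that spare the chloride and the terminal alkene.

Step 5
Reactants: 6 (5S,6S)-6-allyl-5-chloro-2,6-dimethylcyclohex-2-en-1-one
Product: 8 (2S,3S,5S)-2-allyl-3-chloro-5-hydroxy-2,6-dimethylcyclohexan-1-one (C6 epimers), via β-boryl ketone 7 (not isolated)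
Conditions: B2pin2, CuCl (5 mol %), DPEphos (5 mol %), NaOt-Bu (10 mol %), MeOH, THF, rt; then NaBO3·4H2O, THF/H2O, rt
Reagents that add atoms: bis(pinacolato)diboron, CC1(C)OB(OC1(C)C)B1OC(C)(C)C(C)(C)O1 (boron stays only in 7); sodium perborate, O[B-]1(O)OO[B-](O)(O)OO1.[Na+].[Na+] (oxygen atom of 8)
Why: Copper-catalysed conjugate borylation followed by stereoretentive C–B oxidation: as in conjugate additions to 5-substituted cyclohexenones, the boryl–copper species attacks C1 axially on the half-chair that keeps Cl and allyl equatorial, that is trans to the C3 chlorine, which sets the 1α oxygen under conditions too weakly basic for vinylogous loss of HCl.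

Step 6
Reactants: 8 (2S,3S,5S)-2-allyl-3-chloro-5-hydroxy-2,6-dimethylcyclohexan-1-one
Product: 9 (2S,3S,5S)-2-allyl-5-[(tert-butyldimethylsilyl)oxy]-3-chloro-2,6-dimethylcyclohexan-1-one (C6 epimers)
Conditions: t-BuMe2SiOTf, 2,6-lutidine, CH2Cl2, −78 to 0 °C
Reagents that add atoms: tert-butyldimethylsilyl trifluoromethanesulfonate, CC(C)(C)[Si](C)(C)OS(=O)(=O)C(F)(F)F
Why: Silyl ether formation with the triflate and a hindered, weak base protects the axial β-hydroxy ketone without dehydration.

Step 7
Reactants: 9 silyl-protected β-hydroxy ketone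
Product: 10 (3S,5S,6S)-6-allyl-3-[(tert-butyldimethylsilyl)oxy]-5-chloro-2,6-dimethylcyclohex-1-en-1-yl trifluoromethanesulfonate
Conditions: Tf2O, 2,6-di-tert-butyl-4-methylpyridine, CH2Cl2, 0 °C to rt
Reagents that add atoms: trifluoromethanesulfonic anhydride, O=S(=O)(OS(=O)(=O)C(F)(F)F)C(F)(F)F
Why: Enol triflate formation by O-triflation and proton loss avoids a metal enolate that could expel the aligned β-silyloxy group, and since C4 is quaternary only the C5=C10 regioisomer can form.

Step 8
Reactants: 10 enol triflate
Product: 11 tert-butyl{[(1S,4S,5S)-4-allyl-5-chloro-2,4-dimethyl-3-vinylcyclohex-2-en-1-yl]oxy}dimethylsilane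
Conditions: CH2=CHSnBu3, Pd(PPh3)4 (5 mol %), LiCl, THF, 65 °C
Reagents that add atoms: tributyl(vinyl)stannane, C=C[Sn](CCCC)(CCCC)CCCC
Why: Stille coupling of a 2,6,6-trisubstituted cyclohexenyl triflate installs C6=C7 under neutral conditions; the unactivated secondary chloride does not add oxidatively to zerovalent palladium.

Step 9
Reactants: 11 silyl-protected diene
Product: 12 (1S,4S,5S)-4-allyl-5-chloro-2,4-dimethyl-3-vinylcyclohex-2-en-1-ol
Conditions: Bu4NF, THF, 0 °C to rt
Reagents that add atoms: none
Why: Fluoride desilylation frees the acid-sensitive dienylic alcohol without ionising it, and the equatorial, neopentyl-type chloride has no antiperiplanar hydrogen for E2 loss.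

Step 10
Reactants: 13 methyl propiolate
Product: 14 4-methoxy-4-oxobut-2-ynoic acid
Conditions: LiN(SiMe3)2, THF, −78 °C; CO2 (g); then 1 M HCl
Reagents that add atoms: carbon dioxide, O=C=O
Why: Carboxylation of the lithium acetylide at low temperature gives the half ester directly and avoids partial saponification of the diester, in which alkoxide would add to the triple bond.

Step 11
Reactants: 12 dienol; 14 4-methoxy-4-oxobut-2-ynoic acid
Product: 15 methyl (1S,4S,5S)-4-allyl-5-chloro-2,4-dimethyl-3-vinylcyclohex-2-en-1-yl but-2-ynedioate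
Conditions: DCC, DMAP (5 mol %), CH2Cl2, −20 to 0 °C
Reagents that add atoms: none
Why: Steglich esterification, run cold and with little DMAP as for propiolic acids, acylates O1 with retention at C1 and hangs the dienophile on the α face.

Step 12
Reactants: 15 mixed acetylenedicarboxylate
Product: 16 tricyclic adduct: 11→1α γ-lactone, methyl ester on C8, double bonds C5=C6 and C8=C9, 3β-Cl, 4α-allyl, 4β-Me, 10β-Me
Conditions: PhMe (0.01 M), BHT (cat.), 110 °C
Reagents that add atoms: none
Why: Concerted thermal [4+2] cycloaddition of the s-cis diene C10=C5–C6=C7 with the tethered alkyne C9≡C8 forms C9–C10 and C7–C8 in one event. The closest known reaction types are the ester-tethered type 1 intramolecular Diels–Alder reaction of penta-2,4-dienyl maleates, fumarates and propiolates and the intermolecular cycloaddition of 2-alkyl-1-vinylcyclohexenes with acetylenedicarboxylates. Ring B closes as the six-membered cycloaddition ring and the γ-lactone (O1–C1–C10–C9–C11) closes in the fused mode over the three-atom tether C1–O–C11, the bridged mode being excluded because it would need a bridgehead double bond. The only new stereocentre, quaternary C10, is controlled by C1: the short tether can deliver C9 only to the α face on which O1 stands, so the lactone is cis-fused to ring A and the methyl group is pushed to the β face. The step needs facial, regio- and chemoselectivity, which are secured by the tether, by the ground-state half-chair of ring A (Cl and allyl equatorial, O1 pseudoaxial and already over the diene) and by the unconjugated nature of the C4 allyl group; a linear dienophile raises no endo/exo question, and activation of both alkyne carbons lets the bond to fully substituted C10 form. The adduct also leaves C11 (lactone) and C12 (methyl ester) differentiated and keeps C5 and C9 unsaturated so that these two centres can be set later.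

Step 13
Reactants: 16 tricyclic adduct
Product: 17 conjugated diene lactone: double bonds C6=C7 and C8=C9, 5α-H (trans ring fusion), otherwise as 16
Conditions: DBU (0.5 equiv), THF, 40 °C
Reagents that add atoms: none
Why: Base-catalysed prototropic isomerisation: DBU removes a doubly allylic C7 proton (γ to the lactone carbonyl) and the extended enolate is reprotonated at C5 to give the fully conjugated C6=C7–C8=C9–C11=O system, and because C5–H stays vinylogously acidic the ring fusion equilibrates to the more stable trans (5α-H) arrangement.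

Step 14
Reactants: 17 conjugated diene lactone
Product: 19 Δ7 lactone ester (C7=C8; 5α-H; 9β-H), via lithium lactone dienolate 18 (not isolated)
Conditions: LiBH(s-Bu)3 (1.1 equiv), THF, −78 °C; then AcOH, −78 °C
Reagents that add atoms: none
Why: 1,6-Conjugate hydride addition: the β-carbon C8 is fully substituted, so the bulky borohydride attacks the δ-carbon C6, and kinetic α-protonation of the dienolate at C9 leaves C7=C8 conjugated with the ester; the lactone ring forces this proton onto the β face (a provisional configuration, corrected in step 17), and the allyl group and the alkyl chloride are inert to the reagent.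

Step 15
Reactants: 19 Δ7 lactone ester; 20 2-methylbut-3-en-2-ol
Product: 21 Δ7 lactone ester carrying the (E)-4-hydroxy-4-methylpent-2-enyl chain on C4
Conditions: second-generation Grubbs catalyst (H2IMes)(PCy3)Cl2Ru=CHPh (5 mol %), 20 (8 equiv), CH2Cl2, 40 °C
Reagents that add atoms: none
Why: Olefin cross metathesis of a terminal alkene with an unprotected tertiary allylic alcohol, which homodimerises slowly, is E-selective, and the trisubstituted electron-poor C7=C8 bond takes no part.

Step 16
Reactants: 21 lactone with complete side chain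
Product: 22 11,1α-lactol (mixture of C11 anomers), methyl ester intact
Conditions: i-Bu2AlH (2.2 equiv), CH2Cl2, −78 °C; aq. KNaC4H4O6 (potassium sodium tartrate)
Reagents that add atoms: none
Why: Partial reduction of a lactone to a lactol: after one equivalent is used up by the tertiary alcohol, the non-conjugated γ-lactone (fixed E ester geometry) should be attacked faster than the α,β-unsaturated methyl ester, and its tetrahedral aluminate persists at −78 °C.

Step 17
Reactants: 22 lactol
Product: 24 CNP0167913.1, via tripotassium dienolate 23 (not isolated)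
Conditions: KN(SiMe3)2 (3.5 equiv), THF, −78 to −40 °C; then cannulated into AcOH/THF, −78 °C
Reagents that add atoms: none
Why: Ring–chain opening of the lactolate and α-deprotonation give an extended enolate with planar C9, and kinetic protonation of such dienolates takes place at the α-carbon and axially, here from the α face anti to the C10 methyl group and next to the 1α oxygen, which can relay the proton; this gives 9α-H with the 9β-formyl group, and that aldehyde cannot close onto the axial 1α-OH, so it leaves the ring–chain equilibrium while any 9α-aldehyde returns to 22 and can be resubmitted.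

Compound list
1 | 2-methylcyclohex-2-en-1-one | CC1=CCCCC1=O | starting material
2 | (S)-1-allyl-2-methylcyclohex-2-en-1-ol | C=CC[C@@]1(O)CCCC=C1C | intermediate
3 | (2S,3S)-2-allyl-3-chloro-2-methylcyclohexan-1-one | O=C1CCC[C@H](Cl)[C@@]1(C)CC=C | intermediate
4 | (2S,3S)-2-allyl-3-chloro-2,6-dimethylcyclohexan-1-one (C6 epimers) | O=C1C(C)CC[C@H](Cl)[C@@]1(C)CC=C | intermediate
5 | trimethylsilyl enol ether of 4 (not isolated) | C[Si](C)(C)OC1=C(C)CC[C@H](Cl)[C@@]1(C)CC=C | intermediate
6 | (5S,6S)-6-allyl-5-chloro-2,6-dimethylcyclohex-2-en-1-one | O=C1C(C)=CC[C@H](Cl)[C@@]1(C)CC=C | intermediate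
7 | β-boryl ketone, 1α-Bpin (not isolated) | O=C1C(C)[C@@H](B2OC(C)(C)C(C)(C)O2)C[C@H](Cl)[C@@]1(C)CC=C | intermediate
8 | (2S,3S,5S)-2-allyl-3-chloro-5-hydroxy-2,6-dimethylcyclohexan-1-one (C6 epimers) | O=C1C(C)[C@@H](O)C[C@H](Cl)[C@@]1(C)CC=C | intermediate
9 | tert-butyldimethylsilyl ether of 8 | O=C1C(C)[C@@H](O[Si](C)(C)C(C)(C)C)C[C@H](Cl)[C@@]1(C)CC=C | intermediate
10 | (3S,5S,6S)-6-allyl-3-[(tert-butyldimethylsilyl)oxy]-5-chloro-2,6-dimethylcyclohex-1-en-1-yl triflate | FC(F)(F)S(=O)(=O)OC1=C(C)[C@@H](O[Si](C)(C)C(C)(C)C)C[C@H](Cl)[C@@]1(C)CC=C | intermediate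
11 | silyl ether of dienol 12 | C=CC1=C(C)[C@@H](O[Si](C)(C)C(C)(C)C)C[C@H](Cl)[C@@]1(C)CC=C | intermediate
12 | (1S,4S,5S)-4-allyl-5-chloro-2,4-dimethyl-3-vinylcyclohex-2-en-1-ol | C=CC1=C(C)[C@@H](O)C[C@H](Cl)[C@@]1(C)CC=C | intermediate
13 | methyl propiolate | COC(=O)C#C | starting material
14 | 4-methoxy-4-oxobut-2-ynoic acid | COC(=O)C#CC(=O)O | intermediate
15 | methyl (1S,4S,5S)-4-allyl-5-chloro-2,4-dimethyl-3-vinylcyclohex-2-en-1-yl but-2-ynedioate | COC(=O)C#CC(=O)O[C@H]1C[C@H](Cl)[C@@](C)(CC=C)C(C=C)=C1C | intermediate
16 | Diels–Alder adduct (C5=C6, C8=C9, 11→1α lactone) | COC(=O)C1=C2C(=O)O[C@H]3C[C@H](Cl)[C@@](C)(CC=C)C(=CC1)[C@@]23C | intermediate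
17 | conjugated diene lactone (C6=C7, C8=C9, 5α-H) | COC(=O)C1=C2C(=O)O[C@H]3C[C@H](Cl)[C@@](C)(CC=C)[C@H](C=C1)[C@@]23C | intermediate
18 | lithium lactone dienolate (not isolated) | COC(=O)C1=CC[C@H]2[C@](C)(CC=C)[C@@H](Cl)C[C@@H]3OC([O-])=C1[C@]23C.[Li+] | intermediate
19 | Δ7 lactone ester (5α-H, 9β-H) | COC(=O)C1=CC[C@H]2[C@](C)(CC=C)[C@@H](Cl)C[C@@H]3OC(=O)[C@H]1[C@]23C | intermediate
20 | 2-methylbut-3-en-2-ol | C=CC(C)(C)O | starting material
21 | Δ7 lactone ester with the (E)-4-hydroxy-4-methylpent-2-enyl chain | COC(=O)C1=CC[C@H]2[C@](C)(C/C=C/C(C)(C)O)[C@@H](Cl)C[C@@H]3OC(=O)[C@H]1[C@]23C | intermediate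
22 | 11,1α-lactol (C11 anomers) | COC(=O)C1=CC[C@H]2[C@](C)(C/C=C/C(C)(C)O)[C@@H](Cl)C[C@@H]3OC(O)[C@H]1[C@]23C | intermediate
23 | tripotassium salt of the ring-opened dienolate (not isolated) | COC(=O)C1=CC[C@H]2[C@](C)(C/C=C/C(C)(C)[O-])[C@@H](Cl)C[C@H]([O-])[C@]2(C)C1=C[O-].[K+].[K+].[K+] | intermediate
24 | CNP0167913.1: methyl 3β-chloro-9β-formyl-1α-hydroxy-4α-[(E)-4-hydroxy-4-methylpent-2-enyl]-4β,10β-dimethyl-trans-Δ7-octalin-8-carboxylate | COC(=O)C1=CC[C@H]2[C@](C)(C/C=C/C(C)(C)O)[C@@H](Cl)C[C@H](O)[C@]2(C)[C@H]1C=O | target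

Total step count: 17. Longest linear sequence: 16 (steps 1–9 and 11–17).

Steps most likely to fail

Step 2. The 1,2-allyl shift may be outrun by proton loss from the chloronium ion (ene-type allylic chlorination) or by attack of the hydroxyl group on it.
- The fallback sets out from 2 and returns at 3.
- Hydroxyl-directed epoxidation (VO(acac)2, t-BuOOH) gives the syn epoxy alcohol F1.
- A ZnBr2-promoted semipinacol rearrangement moves the allyl group anti to the epoxide C–O bond and gives (2R,3S)-2-allyl-3-hydroxy-2-methylcyclohexan-1-one F2.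
- Acylation with methyl chlorooxoacetate gives the methyl oxalate F3, and CsOH gives the caesium oxalate F4.
- Visible-light radical deoxychlorination ([Ir(dF(CF3)ppy)2(dtbbpy)]PF6, ethyl trichloroacetate) then replaces the oxalate by chlorine. It runs through the C3 radical, which should take up chlorine on the face away from the allyl group, to give 3.

Step 17. Protonation of the extended enolate may take place on the wrong face or at C7, and any 9α-aldehyde closes back to the lactol.
- The fallback sets out from 21 and returns at 24. It relies on thermodynamic instead of kinetic control, at the amide oxidation level.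
- Me2AlN(OMe)Me (from AlMe3 and MeNHOMe·HCl) opens the lactone to the 9α hydroxy Weinreb amide F5.
- Et3SiOTf with 2,6-lutidine gives the bis(triethylsilyl) ether F6, which can no longer relactonise.
- DBU in warm toluene equilibrates C9. The syn-axial contact between 1α-OSiEt3 and the 9α-amide should drive the mixture to the 9β Weinreb amide F7.
- i-Bu2AlH at −78 °C gives the bis-silylated 9β-aldehyde F8, and HF·pyridine removes both silyl groups to give 24.

Step 14. The hydride may attack the lactone carbonyl group, or fail to reach C6 beside the congested ring fusion.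
- The fallback sets out from 16 and returns at 21, bypassing 17 and 19.
- Cross metathesis of 16 with 20 gives the side-chain adduct F9.
- Hydrogen-atom-transfer hydrogenation (Mn(dpm)3, PhSiH3, t-BuOOH, i-PrOH) of the electron-rich trisubstituted C5=C6 bond, through the tertiary C5 radical, gives the trans-fused Δ8 lactone F10. The 1,2-disubstituted side-chain alkene and the electron-poor tetrasubstituted C8=C9 bond are far less reactive toward hydrogen-atom transfer.
- γ-Deprotonation at C7 with LiN(i-Pr)2 and kinetic α-protonation at C9 (deconjugation) give 21.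

Further compounds
F1 | step 2 | syn epoxy alcohol: 1-allyl-2,3-epoxy-2-methylcyclohexan-1-ol, epoxide on the face of the OH group | C=CC[C@@]1(O)CCC[C@@H]2O[C@]12C
F2 | step 2 | (2R,3S)-2-allyl-3-hydroxy-2-methylcyclohexan-1-one | O=C1CCC[C@H](O)[C@@]1(C)CC=C
F3 | step 2 | methyl oxalate of F2 | O=C1CCC[C@H](OC(=O)C(=O)OC)[C@@]1(C)CC=C
F4 | step 2 | caesium oxalate of F2 | O=C1CCC[C@H](OC(=O)C(=O)[O-])[C@@]1(C)CC=C.[Cs+]
F5 | step 17 | 9α hydroxy Weinreb amide | COC(=O)C1=CC[C@H]2[C@](C)(C/C=C/C(C)(C)O)[C@@H](Cl)C[C@H](O)[C@]2(C)[C@@H]1C(=O)N(C)OC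
F6 | step 17 | bis(triethylsilyl) ether of F5 | COC(=O)C1=CC[C@H]2[C@](C)(C/C=C/C(C)(C)O[Si](CC)(CC)CC)[C@@H](Cl)C[C@H](O[Si](CC)(CC)CC)[C@]2(C)[C@@H]1C(=O)N(C)OC
F7 | step 17 | 9β Weinreb amide, bis(triethylsilyl) ether | COC(=O)C1=CC[C@H]2[C@](C)(C/C=C/C(C)(C)O[Si](CC)(CC)CC)[C@@H](Cl)C[C@H](O[Si](CC)(CC)CC)[C@]2(C)[C@H]1C(=O)N(C)OC
F8 | step 17 | bis(triethylsilyl) ether of 24 | COC(=O)C1=CC[C@H]2[C@](C)(C/C=C/C(C)(C)O[Si](CC)(CC)CC)[C@@H](Cl)C[C@H](O[Si](CC)(CC)CC)[C@]2(C)[C@H]1C=O
F9 | step 14 | adduct 16 carrying the (E)-4-hydroxy-4-methylpent-2-enyl chain | COC(=O)C1=C2C(=O)O[C@H]3C[C@H](Cl)[C@@](C)(C/C=C/C(C)(C)O)C(=CC1)[C@@]23C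
F10 | step 14 | trans-fused Δ8 lactone ester (5α-H) with complete side chain | COC(=O)C1=C2C(=O)O[C@H]3C[C@H](Cl)[C@@](C)(C/C=C/C(C)(C)O)[C@H](CC1)[C@@]23C
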